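Whatever the flask does, G, X with its Q, and G.X weighed by the G in it add up to the charge, so I reckon in fractions of the charge.

    G + X → 2 X (k1 = 3.7 × 10⁻⁵ /M/s, Ea1 = 72.0 kJ/mol)
    G → X (k2 = 1.1 × 10⁻⁶ /s, Ea2 = 107 kJ/mol)
    Q ⇌ X, rate k3*(cs3 - [X]) while solid is left; crystals form when [X] > cs3 (cs3 = 0.23 M, k3 = 2.3 × 10⁻⁴ /s)
    G + X → G.X (k4 = 8.1 × 10⁻⁶ /M/s, Ea4 = 72.0 kJ/mol)
    (constants at 40 °C)

common to all: G 0.50 M; time 5.0 d

| flask | temperature |
|---|---|
| noon | 40 °C |
| dusk | 25 °C |
| winter | 10 °C |
| autumn | −5 °C |

- the flask that comes out highest in amount of X, in percent of the G charged, or "all alike" when all lie within 1.5 percentage points (noon / dusk / winter / autumn / all alike)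
- X at the end, in percent of the G charged, noon
- X at the end, in percent of the G charged, dusk
- X at the end, in percent of the G charged, winter
- X at the end, in percent of the G charged, autumn

- in percentages every species weighs as the G in it: one G.X counts as two
- for X the Q are counted in
- as a solid, counted per litre of solution: Q
- the constants hold at 40 °C; other temperatures follow from the activation energies

1. The autocatalytic and uncatalysed steps speed up by 100 and 990 from autumn to noon, so I expect noon to lead, and I reckon noon.

2. Each G spent by those steps gains one X; each G spent on G.X loses one. The yield, X gained per G spent (an instantaneous selectivity), is therefore the two gaining rates minus the losing rate, over the sum of the three. It starts at one and sinks as dissolved X grows.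

3. In noon, crystals take up excess X faster than G then falls, 19.9 /d against 0.991 /d, so dissolved X stops near 0.460 of the charge. The yield there is 0.675, the saturated yield: X gained per G spent while the solution stands at solubility.

4. With the charge spent, X in noon is at least the saturated yield, 0.675. Replacing the climb to solubility by its mean yield, the chord, caps X at 0.764. Integrating the curve leaves 0.365 of the charge as G at saturation, so X comes to 0.707 once that G is spent too.

5. Saturation in noon comes after 1.56 d if G stays at its charge, and 2.29 d if G stands at its mean. The G left at the end then puts X in noon between 69.0% and 69.9%.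

6. The forecast says noon comes out highest, with noon 69.4%, dusk 12.7%, winter 0.72% and autumn 0.05%; its noon value lies inside my bracket. Its ground: “About 0.68 X forms per G consumed”.

The flasks give noon 69.3%, dusk 12.7%, winter 0.722% and autumn 0.0495%, so noon leads and the forecast stands. Its noon value belongs to the asked time: noon read at 30 h holds 22.6%. Between 2.50 d and 5.00 d, noon gains 0.675 X per G spent, close to the saturated yield of 0.675. The noon flask charged with 0.20 M of G holds Q 0% and has spent 82.7%, so the saturated yield asks for at least 55.9% X, and it holds more, 63.0%.

All constants belong to no real substance; the flask was simulated.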